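**Retrosynthetic overview**

1. The target comes from acidic removal of two ring B MOM ethers; before that, the C8 1,1-dimethylallyl group comes from an aromatic Claisen rearrangement of a 7-O-prenyl ether (O7–C bond exchanged for a C8–C bond).
2. O7 and O5 are each brought in by SNAr on a 5,7-difluoroisoflavone: prenyl alkoxide at C7, then a hydroxide surrogate at C5.
3. The strategy rests on ring A: C8a (bearing O1), C5 and C7 are the two ortho positions and the para position of C4a, which carries the C4 carbonyl, so all three aryl C–O bonds map onto the C–F bonds of a 2,4,6-trifluorobenzoyl group. The O1–C8a bond is closed by intramolecular SNAr of a hydroxymethylene ketone.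
4. The hydroxymethylene ketone comes from C-formylation of a deoxybenzoin, itself made from 2,4,6-trifluorophenyllithium and the Weinreb amide of MOM-protected 2,4-dihydroxyphenylacetic acid.
5. Rings A and B are bought; ring C (the pyranone) is the only ring formed, in step 6.

Key step: step 6

Remark on the chemistry: the target is achiral. The hydroxymethylene ketone of step 5 is drawn as its chelated Z enol, in equilibrium with the ketoaldehyde. The tetrahedral adduct of step 4 and the dienone of step 9 are transient racemates, so no configuration has to be controlled.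

**Route**

Step 1
Reactants: 1 2,4-dihydroxyphenylacetic acid
Product: 2 methyl 2-(2,4-dihydroxyphenyl)acetate
Conditions: MeOH, H2SO4 (cat.), reflux
Reagents that add atoms: methanol, CO
Why: Fischer esterification in a large excess of methanol, in which any benzofuranone lactone formed from the ortho phenol is reopened by the solvent to the same methyl ester.

Step 2
Reactants: 2 methyl 2-(2,4-dihydroxyphenyl)acetate
Product: 3 methyl 2-[2,4-bis(methoxymethoxy)phenyl]acetate
Conditions: MOMCl, i-Pr2NEt, CH2Cl2, 0 °C → rt
Reagents that add atoms: chloromethyl methyl ether (MOMCl), COCCl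
Why: O-alkylation of both phenols by the methoxymethyl oxocarbenium ion under an amine base too weak to enolise the ester, giving acetal ethers that tolerate organolithiums, alkoxides and the later Lewis acid and leave with mild acid at the end.

Step 3
Reactants: 3 methyl 2-[2,4-bis(methoxymethoxy)phenyl]acetate
Product: 4 2-[2,4-bis(methoxymethoxy)phenyl]-N-methoxy-N-methylacetamide
Conditions: MeNH(OMe)·HCl, i-PrMgCl, THF, −20 → 0 °C
Reagents that add atoms: N,O-dimethylhydroxylamine hydrochloride, CNOC.Cl
Why: Weinreb amide formation by direct aminolysis of the ester with the chloromagnesium amide made in the flask, a standard conversion of arylacetic esters that stops cleanly at the amide.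

Step 4
Reactants: 4 2-[2,4-bis(methoxymethoxy)phenyl]-N-methoxy-N-methylacetamide; 5 1,3,5-trifluorobenzene
Product: 8 2-[2,4-bis(methoxymethoxy)phenyl]-1-(2,4,6-trifluorophenyl)ethan-1-one, via 2,4,6-trifluorophenyllithium 6 (not isolated), via lithium hemiaminal chelate 7 (not isolated)
Conditions: 5 (1.5 equiv), n-BuLi (1.4 equiv), THF, −78 °C; then 4, −78 °C; aq NH4Cl at −78 °C
Reagents that add atoms: none
Why: Deprotonative lithiation of the C–H flanked by two fluorines followed by Weinreb ketone synthesis, in which chelate 7 holds the tetrahedral stage until the cold quench so that no tertiary alcohol forms, while −78 °C prevents LiF loss to the aryne and should let carbonyl addition outrun enolisation of the benzylic CH2.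

Step 5
Reactants: 8 2-[2,4-bis(methoxymethoxy)phenyl]-1-(2,4,6-trifluorophenyl)ethan-1-one; 9 ethyl formate
Product: 10 (Z)-3-hydroxy-2-[2,4-bis(methoxymethoxy)phenyl]-1-(2,4,6-trifluorophenyl)prop-2-en-1-one
Conditions: LiN(SiMe3)2 (1.1 equiv), THF, −78 °C; HCO2Et (3 equiv), −78 → 0 °C; AcOH, then water
Reagents that add atoms: none
Why: Crossed Claisen condensation (C-formylation) of the ketone enolate with ethyl formate, driven by formation of the stabilised β-ketoaldehyde enolate and run with one equivalent of a non-nucleophilic amide base so that only neutral ethanol, not ethoxide, is present beside the fluorinated ring.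

Step 6
Reactants: 10 (Z)-3-hydroxy-2-[2,4-bis(methoxymethoxy)phenyl]-1-(2,4,6-trifluorophenyl)prop-2-en-1-one
Product: 11 5,7-difluoro-3-[2,4-bis(methoxymethoxy)phenyl]chromen-4-one
Conditions: K2CO3 (2 equiv), MeCN, rt → 50 °C
Reagents that add atoms: none
Why: K2CO3 deprotonates the acidic enol of 10, and the enolate oxygen adds to an ortho C–F carbon of the trifluorobenzoyl ring to give a Meisenheimer adduct whose charge is taken up by the ketone and the two other fluorines, after which fluoride leaves and the O1–C8a bond is in place. The closest known reaction type is the closure of chromones and 4-quinolones by intramolecular SNAr of ortho-fluoroaroyl enolates and enaminones. Ring C closes by six-membered addition–elimination at an sp2 aryl carbon, formally a 6-exo-trig attack on the C8a=C8 bond of the arene. No stereocentre is formed, and the enol geometry is not a control element because the β-ketoaldehyde enolate rotates freely into the Z form that places its oxygen next to the aroyl group. The step needs O- over C-cyclisation and ortho over para attack, and geometry secures both: the central carbon could only close a four-membered ring, the para fluorine is out of reach, and the two ortho fluorines are equivalent by the symmetry of the ring. Carbonate in acetonitrile is not nucleophilic, so the C5 and C7 fluorines, which become more activated once the carbonyl is held coplanar in the pyranone, should be left untouched for the later substitutions.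

Step 7
Reactants: 11 5,7-difluoro-3-[2,4-bis(methoxymethoxy)phenyl]chromen-4-one; 12 3-methylbut-2-en-1-ol
Product: 13 5-fluoro-7-(3-methylbut-2-enyloxy)-3-[2,4-bis(methoxymethoxy)phenyl]chromen-4-one
Conditions: 12 (1.1 equiv), KN(SiMe3)2 (1.0 equiv), 18-crown-6, THF, alkoxide added slowly to 11, −40 → 0 °C
Reagents that add atoms: none
Why: Intermolecular SNAr (addition–elimination) at C7, the fluorine para to the carbonyl-bearing C4a, where the crown-sequestered potassium alkoxide has no cation to guide it to the peri C5–F and the new 7-alkoxy group donates into the carbonyl and so slows a second substitution.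

Step 8
Reactants: 13 5-fluoro-7-(3-methylbut-2-enyloxy)-3-[2,4-bis(methoxymethoxy)phenyl]chromen-4-one
Product: 15 5-hydroxy-7-(3-methylbut-2-enyloxy)-3-[2,4-bis(methoxymethoxy)phenyl]chromen-4-one, via 5-[2-(methylsulfonyl)ethoxy] ether 14 (not isolated)
Conditions: MeSO2CH2CH2OH (2 equiv), NaH (4 equiv), DMF, 0 °C → rt; aq NH4Cl
Reagents that add atoms: 2-(methylsulfonyl)ethanol, CS(=O)(=O)CCO
Why: SNAr at C5 (ortho to C4a, with sodium bridging the carbonyl oxygen and the incoming alkoxide) followed in the same flask by E1cB β-elimination of ether 14, which releases the chelated 5-phenoxide and methyl vinyl sulfone, so the C5 hydroxyl arrives without free hydroxide that would open the pyranone at C2.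

Step 9
Reactants: 15 5-hydroxy-7-(3-methylbut-2-enyloxy)-3-[2,4-bis(methoxymethoxy)phenyl]chromen-4-one
Product: 17 5,7-dihydroxy-8-(2-methylbut-3-en-2-yl)-3-[2,4-bis(methoxymethoxy)phenyl]chromen-4-one, via C8 dienone 16 (not isolated)
Conditions: Eu(fod)3 (10 mol %), acid-free CHCl3, 60–70 °C, sealed tube
Reagents that add atoms: none
Why: Aromatic Claisen rearrangement ([3,3]-sigmatropic) catalysed by the oxophilic complex Eu(fod)3 bound at the 5-hydroxy-4-keto site, in which the allyl unit is transposed so that its tertiary carbon bonds to C8, the ortho position across the C7–C8 bond that is expected to carry the higher double-bond character in a chelated 7-alkoxychromone, before dienone 16 tautomerises to the phenol.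

Step 10
Reactants: 17 5,7-dihydroxy-8-(2-methylbut-3-en-2-yl)-3-[2,4-bis(methoxymethoxy)phenyl]chromen-4-one
Product: 18 5,7-dihydroxy-3-(2,4-dihydroxyphenyl)-8-(2-methylbut-3-en-2-yl)chromen-4-one
Conditions: HCl (about 1.5 M), MeOH–THF, rt → 40 °C
Reagents that add atoms: none
Why: Acid-catalysed acetal cleavage (transacetalisation to dimethoxymethane) of the two aryl MOM ethers under conditions mild enough that the monosubstituted alkene, which would have to protonate to a secondary cation, should not cyclise onto the 7-hydroxyl.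

**Compound list**

1 | 2,4-dihydroxyphenylacetic acid | OC(=O)Cc1ccc(O)cc1O | starting material
2 | methyl 2-(2,4-dihydroxyphenyl)acetate | COC(=O)Cc1ccc(O)cc1O | intermediate
3 | methyl 2-[2,4-bis(methoxymethoxy)phenyl]acetate | COC(=O)Cc1ccc(OCOC)cc1OCOC | intermediate
4 | 2-[2,4-bis(methoxymethoxy)phenyl]-N-methoxy-N-methylacetamide | CON(C)C(=O)Cc1ccc(OCOC)cc1OCOC | intermediate
5 | 1,3,5-trifluorobenzene | Fc1cc(F)cc(F)c1 | starting material
6 | 2,4,6-trifluorophenyllithium | [Li]c1c(F)cc(F)cc1F | intermediate (not isolated)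
7 | lithium 2-[2,4-bis(methoxymethoxy)phenyl]-1-[methoxy(methyl)amino]-1-(2,4,6-trifluorophenyl)ethan-1-olate (racemic) | [Li+].[O-]C(Cc1ccc(OCOC)cc1OCOC)(N(C)OC)c1c(F)cc(F)cc1F | intermediate (not isolated)
8 | 2-[2,4-bis(methoxymethoxy)phenyl]-1-(2,4,6-trifluorophenyl)ethan-1-one | COCOc1ccc(CC(=O)c2c(F)cc(F)cc2F)c(OCOC)c1 | intermediate
9 | ethyl formate | CCOC=O | starting material
10 | (Z)-3-hydroxy-2-[2,4-bis(methoxymethoxy)phenyl]-1-(2,4,6-trifluorophenyl)prop-2-en-1-one | O/C=C(/c1ccc(OCOC)cc1OCOC)C(=O)c1c(F)cc(F)cc1F | intermediate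
11 | 5,7-difluoro-3-[2,4-bis(methoxymethoxy)phenyl]chromen-4-one | COCOc1ccc(-c2coc3cc(F)cc(F)c3c2=O)c(OCOC)c1 | intermediate
12 | 3-methylbut-2-en-1-ol | CC(C)=CCO | starting material
13 | 5-fluoro-7-(3-methylbut-2-enyloxy)-3-[2,4-bis(methoxymethoxy)phenyl]chromen-4-one | COCOc1ccc(-c2coc3cc(OCC=C(C)C)cc(F)c3c2=O)c(OCOC)c1 | intermediate
14 | 7-(3-methylbut-2-enyloxy)-5-[2-(methylsulfonyl)ethoxy]-3-[2,4-bis(methoxymethoxy)phenyl]chromen-4-one | COCOc1ccc(-c2coc3cc(OCC=C(C)C)cc(OCCS(C)(=O)=O)c3c2=O)c(OCOC)c1 | intermediate (not isolated)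
15 | 5-hydroxy-7-(3-methylbut-2-enyloxy)-3-[2,4-bis(methoxymethoxy)phenyl]chromen-4-one | COCOc1ccc(-c2coc3cc(OCC=C(C)C)cc(O)c3c2=O)c(OCOC)c1 | intermediate
16 | 5-hydroxy-8-(2-methylbut-3-en-2-yl)-3-[2,4-bis(methoxymethoxy)phenyl]-8H-chromene-4,7-dione (racemic at C8) | C=CC(C)(C)C1C(=O)C=C(O)C2=C1OC=C(c1ccc(OCOC)cc1OCOC)C2=O | intermediate (not isolated)
17 | 5,7-dihydroxy-8-(2-methylbut-3-en-2-yl)-3-[2,4-bis(methoxymethoxy)phenyl]chromen-4-one | COCOc1ccc(-c2coc3c(C(C)(C)C=C)c(O)cc(O)c3c2=O)c(OCOC)c1 | intermediate
18 | 5,7-dihydroxy-3-(2,4-dihydroxyphenyl)-8-(2-methylbut-3-en-2-yl)chromen-4-one | C=CC(C)(C)c1c(O)cc(O)c2c(=O)c(-c3ccc(O)cc3O)coc12 | target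

**Step count**

Total: 10 steps. Longest linear sequence: 10 steps, from 1 to 18; compounds 5, 9 and 12 enter without steps of their own.

**Steps most likely to fail**

Step 9. The allyl unit may migrate to C6 instead of C8, and the Lewis acid may then close the 7-hydroxyl onto the new alkene. The fallback sets out from 13 and rearranges before any C5 oxygen is present, so that the substrate behaves like a simple 7-allyloxychromone, for which ortho migration to C8 is the established course. Heating 13 in N,N-diethylaniline at about 190 °C should lead through 5-fluoro-8-(2-methylbut-3-en-2-yl)-3-[2,4-bis(methoxymethoxy)phenyl]-8H-chromene-4,7-dione F1 to 5-fluoro-7-hydroxy-8-(2-methylbut-3-en-2-yl)-3-[2,4-bis(methoxymethoxy)phenyl]chromen-4-one F2. MOMCl and i-Pr2NEt in CH2Cl2 would cap the 7-hydroxyl to give 5-fluoro-7-(methoxymethoxy)-8-(2-methylbut-3-en-2-yl)-3-[2,4-bis(methoxymethoxy)phenyl]chromen-4-one F3. 2-(Methylsulfonyl)ethanol and NaH in DMF would then replace the C5 fluorine through 7-(methoxymethoxy)-8-(2-methylbut-3-en-2-yl)-5-[2-(methylsulfonyl)ethoxy]-3-[2,4-bis(methoxymethoxy)phenyl]chromen-4-one F4 and give 5-hydroxy-7-(methoxymethoxy)-8-(2-methylbut-3-en-2-yl)-3-[2,4-bis(methoxymethoxy)phenyl]chromen-4-one F5. HCl in MeOH–THF would remove all three MOM groups, and the route is rejoined at the target 18.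

Step 7. The alkoxide may attack the peri C5–F, substitute twice, or sit reversibly at C2, giving mixtures. The fallback sets out from 11 and makes the site of first attack irrelevant. Benzyl alcohol (2.5 equiv) and NaH in DMF at rt → 60 °C, with a mildly acidic work-up, should displace both fluorides to give 5,7-bis(benzyloxy)-3-[2,4-bis(methoxymethoxy)phenyl]chromen-4-one F6. Hydrogenolysis with H2 over palladium on carbon (Pd/C) in EtOAc, stopped after two equivalents, would give 5,7-dihydroxy-3-[2,4-bis(methoxymethoxy)phenyl]chromen-4-one F7. 1-Bromo-3-methylbut-2-ene and K2CO3 in acetone at rt should alkylate only the 7-hydroxyl, the 5-hydroxyl being held in the hydrogen bond to the C4 carbonyl. This comes back to the route at 15 and also bypasses step 8.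

Step 8. The sulfonylethoxide may undergo β-elimination before it has substituted, releasing hydroxide that opens the pyranone at C2 with loss of that carbon as formate; substitution on the donor-substituted ring may also be slow. The fallback sets out from 13 and separates substitution from unmasking. The sodium alkoxide of 4-methoxybenzyl alcohol (NaH, DMF, rt), which cannot release hydroxide, should give 5-(4-methoxybenzyloxy)-7-(3-methylbut-2-enyloxy)-3-[2,4-bis(methoxymethoxy)phenyl]chromen-4-one F8. Oxidative cleavage with DDQ in CH2Cl2–pH 7 buffer at 0 °C would then free the 5-hydroxyl, and the route is rejoined at 15.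

**Further compounds**

F1 | step 9 | 5-fluoro-8-(2-methylbut-3-en-2-yl)-3-[2,4-bis(methoxymethoxy)phenyl]-8H-chromene-4,7-dione (racemic at C8) | C=CC(C)(C)C1C(=O)C=C(F)C2=C1OC=C(c1ccc(OCOC)cc1OCOC)C2=O
F2 | step 9 | 5-fluoro-7-hydroxy-8-(2-methylbut-3-en-2-yl)-3-[2,4-bis(methoxymethoxy)phenyl]chromen-4-one | COCOc1ccc(-c2coc3c(C(C)(C)C=C)c(O)cc(F)c3c2=O)c(OCOC)c1
F3 | step 9 | 5-fluoro-7-(methoxymethoxy)-8-(2-methylbut-3-en-2-yl)-3-[2,4-bis(methoxymethoxy)phenyl]chromen-4-one | COCOc1ccc(-c2coc3c(C(C)(C)C=C)c(OCOC)cc(F)c3c2=O)c(OCOC)c1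
F4 | step 9 | 7-(methoxymethoxy)-8-(2-methylbut-3-en-2-yl)-5-[2-(methylsulfonyl)ethoxy]-3-[2,4-bis(methoxymethoxy)phenyl]chromen-4-one | COCOc1ccc(-c2coc3c(C(C)(C)C=C)c(OCOC)cc(OCCS(C)(=O)=O)c3c2=O)c(OCOC)c1
F5 | step 9 | 5-hydroxy-7-(methoxymethoxy)-8-(2-methylbut-3-en-2-yl)-3-[2,4-bis(methoxymethoxy)phenyl]chromen-4-one | COCOc1ccc(-c2coc3c(C(C)(C)C=C)c(OCOC)cc(O)c3c2=O)c(OCOC)c1
F6 | step 7 | 5,7-bis(benzyloxy)-3-[2,4-bis(methoxymethoxy)phenyl]chromen-4-one | COCOc1ccc(-c2coc3cc(OCc4ccccc4)cc(OCc4ccccc4)c3c2=O)c(OCOC)c1
F7 | step 7 | 5,7-dihydroxy-3-[2,4-bis(methoxymethoxy)phenyl]chromen-4-one | COCOc1ccc(-c2coc3cc(O)cc(O)c3c2=O)c(OCOC)c1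
F8 | step 8 | 5-(4-methoxybenzyloxy)-7-(3-methylbut-2-enyloxy)-3-[2,4-bis(methoxymethoxy)phenyl]chromen-4-one | COCOc1ccc(-c2coc3cc(OCC=C(C)C)cc(OCc4ccc(OC)cc4)c3c2=O)c(OCOC)c1
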